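**Plan**
Retrosynthesis: the three MOM ethers are removed first; then the C4–C4a acyl–aryl bond of ring C is cut, giving an (S)-3-aryl-3-aryloxypropanoic acid; then the O1–C2 ether bond; then the ring A C–OH and C6–geranyl bonds; last the C2–C3 bond of the β-keto ester.
Forward: ring A is dressed first (geranyl between two MOM ethers by directed lithiation, then OH para to it by C–H borylation/oxidation). The ring B aldehyde is homologated and reduced to the (R)-β-hydroxy ester. The halves are joined through O1, ring C is closed by acylation of ring A, and the MOM groups come off.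
Enabling feature: in ring A the geranyl carbon C6 is para to C8a–O1, so C4a and C8 are equivalent through the twofold axis C6···C8a, and each is ortho or para to all three ring oxygens. Closure at either carbon therefore gives only the 6-geranyl flavanone, and the ring is nucleophilic enough for a cold, Lewis-acid-free acylation that spares the geranyl chain and C2.
Stereochemistry: C2 is set as the (R)-carbinol by asymmetric transfer hydrogenation (step 5) and inverted to (S) in the Mitsunobu etherification (step 6); the (E)-alkene comes from geranyl bromide.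

Key step: step 8

Assumption: flavonoid numbering is used (O1, C2, C3, C4, C4a, C5 to C8, C8a; ring A = phloroglucinol ring, ring B = pendant aryl, ring C = pyranone); geranyl = (2E)-3,7-dimethylocta-2,6-dien-1-yl, MOM = methoxymethyl; compounds 1, 2 and 7 are taken as commercial.

**Step 1**
Reactants: 1 1,3-bis(methoxymethoxy)benzene; 2 geranyl bromide
Product: 4 2-[(2E)-3,7-dimethylocta-2,6-dien-1-yl]-1,3-bis(methoxymethoxy)benzene, via 2-lithio-1,3-bis(methoxymethoxy)benzene 3 (not isolated)
Conditions: n-BuLi (1.1 equiv), THF, 0 °C to rt; then CuI (10 mol%), 2, −78 °C to rt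
Reagents that add atoms: n-butyllithium [Li]CCCC (lithium of intermediate 3 only)
Why: Directed ortho-metalation places lithium at C2 between the two cooperating MOM ethers, and copper-catalysed SN2 allylation of 3 with geranyl bromide forms the aryl–CH2 bond with the (E)-alkene retained, a reaction type well known for MOM-protected resorcinols.

**Step 2**
Reactants: 4 2-geranyl-1,3-bis(methoxymethoxy)benzene
Product: 6 4-[(2E)-3,7-dimethylocta-2,6-dien-1-yl]-3,5-bis(methoxymethoxy)phenol, via arylboronic acid pinacol ester 5 (not isolated)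
Conditions: [Ir(OMe)(cod)]2 (1.5 mol%), 4,4'-di-tert-butyl-2,2'-bipyridine (3 mol%), B2pin2 (1.0 equiv), THF, 60 °C; then 30% aq. H2O2, aq. NaOH, THF, 0 °C
Reagents that add atoms: bis(pinacolato)diboron CC1(C)OB(OC1(C)C)B1OC(C)(C)C(C)(C)O1 (boron of intermediate 5 only); hydrogen peroxide OO
Why: Iridium-catalysed aromatic C–H borylation is sterically controlled and should take the only ring C–H without an ortho substituent (para to geranyl), trisubstituted alkenes being poor substrates for the iridium boryl catalyst, and basic peroxide then oxidises C–B to C–OH without touching the alkenes (one-pot borylation–oxidation to 3,5-disubstituted phenols).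

**Step 3**
Reactants: 7 3-hydroxy-4,5-dimethoxybenzaldehyde
Product: 8 3,4-dimethoxy-5-(methoxymethoxy)benzaldehyde
Conditions: MOMCl, i-Pr2NEt, CH2Cl2, 0 °C to rt
Reagents that add atoms: chloromethyl methyl ether COCCl
Why: Base-mediated O-alkylation of the phenol (Williamson type) installs the same acetal protecting group as on ring A, so that all three can be removed together in the last step.

**Step 4**
Reactants: 8 3,4-dimethoxy-5-(methoxymethoxy)benzaldehyde
Product: 9 ethyl 3-[3,4-dimethoxy-5-(methoxymethoxy)phenyl]-3-oxopropanoate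
Conditions: ethyl diazoacetate, SnCl2 (10 mol%), CH2Cl2, rt
Reagents that add atoms: ethyl diazoacetate CCOC(=O)C=[N+]=[N-]
Why: Roskamp homologation, in which the tin-activated aldehyde is attacked by the diazo carbon and a 1,2-hydride shift with loss of N2 gives the β-keto ester directly.

**Step 5**
Reactants: 9 ethyl 3-[3,4-dimethoxy-5-(methoxymethoxy)phenyl]-3-oxopropanoate
Product: 10 ethyl (3R)-3-[3,4-dimethoxy-5-(methoxymethoxy)phenyl]-3-hydroxypropanoate
Conditions: RuCl[(R,R)-TsDPEN](p-cymene) (1 mol%), HCO2H/Et3N (5:2), DMF, rt to 40 °C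
Reagents that add atoms: none
Why: Noyori asymmetric transfer hydrogenation of an aryl ketone, in which the (R,R)-TsDPEN ruthenium hydride should deliver hydride to the face that gives the (R)-benzylic alcohol, as with acetophenone, and so sets the only stereocentre of the route.

**Step 6**
Reactants: 6 4-geranyl-3,5-bis(methoxymethoxy)phenol; 10 ethyl (3R)-3-[3,4-dimethoxy-5-(methoxymethoxy)phenyl]-3-hydroxypropanoate
Product: 11 ethyl (3S)-3-[3,4-dimethoxy-5-(methoxymethoxy)phenyl]-3-{4-[(2E)-3,7-dimethylocta-2,6-dien-1-yl]-3,5-bis(methoxymethoxy)phenoxy}propanoate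
Conditions: PPh3, DIAD, toluene, 0 °C to rt
Reagents that add atoms: none
Why: Mitsunobu etherification, in which the phenoxide of 6 (its only free OH is the unhindered one para to geranyl) displaces the alkoxyphosphonium ion by SN2 with inversion, turning the (R)-carbinol into the (S)-aryl ether that becomes C2–O1.

**Step 7**
Reactants: 11 ethyl (3S)-3-aryl-3-aryloxypropanoate
Product: 12 (3S)-3-[3,4-dimethoxy-5-(methoxymethoxy)phenyl]-3-{4-[(2E)-3,7-dimethylocta-2,6-dien-1-yl]-3,5-bis(methoxymethoxy)phenoxy}propanoic acid
Conditions: LiOH·H2O, THF/H2O (3:1), 0 °C to rt; then cold 0.5 M aq. HCl to pH 4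
Reagents that add atoms: lithium hydroxide [Li+].[OH-]
Why: Saponification at low temperature, where hydroxide attack at the ester carbonyl should outrun E1cB loss of the aryloxide and the carboxylate formed no longer eliminates, while MOM ethers, alkenes and the stereocentre are inert to aqueous base.

**Step 8**
Reactants: 12 (3S)-3-aryl-3-aryloxypropanoic acid
Product: 14 (2S)-2-[3,4-dimethoxy-5-(methoxymethoxy)phenyl]-6-[(2E)-3,7-dimethylocta-2,6-dien-1-yl]-5,7-bis(methoxymethoxy)-2,3-dihydro-4H-chromen-4-one, via mixed carboxylic trifluoroacetic anhydride 13 (not isolated)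
Conditions: (CF3CO)2O (1.05 equiv), CH2Cl2 (0.02 M), −20 to 0 °C; quench with sat. aq. NaHCO3
Reagents that add atoms: trifluoroacetic anhydride O=C(OC(=O)C(F)(F)F)C(F)(F)F (trifluoroacetyl group of intermediate 13 only)
Why: Trifluoroacetic anhydride converts acid 12 into mixed anhydride 13, whose acyl carbon (or the acylium ion in equilibrium with it) is attacked by the ring A carbon ortho to the ether oxygen, and loss of the proton from the arenium ion gives the aryl ketone with release of trifluoroacetic acid. The closest known reaction type is the intramolecular Friedel–Crafts acylation of 3-aryloxypropanoic acids to chroman-4-ones, which on phloroglucinol ethers needs anhydride activation only. Ring C closes as a six-membered ring in a 6-exo-trig mode at the anhydride carbonyl (6-exo-dig if the free acylium ion reacts). No new stereocentre is formed: C2 comes from step 6 and should survive because it is not enolisable here and its trialkoxyaryl group, with a twisted para-methoxy, stabilises a benzylic cation poorly. The step needs site selectivity between the two carbons ortho to O1 and chemoselectivity over ring B (indanone closure), the geranyl alkenes and the MOM acetals. The two ortho carbons are related by the twofold axis through C6 and C8a, so either gives the 6-geranyl isomer, and each is ortho or para to three oxygens, which makes it far more nucleophilic than any ring B carbon and allows the cold, dilute, Lewis-acid-free medium that should leave acetals and alkenes alone.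

**Step 9**
Reactants: 14 (2S)-tris-MOM flavanone
Product: 15 (2S)-6-[(2E)-3,7-dimethylocta-2,6-dien-1-yl]-5,7-dihydroxy-2-(3-hydroxy-4,5-dimethoxyphenyl)-2,3-dihydro-4H-chromen-4-one
Conditions: HCl (1.25 M in MeOH), MeOH/THF, rt (to 40 °C if needed)
Reagents that add atoms: none
Why: Acid-catalysed acetal exchange with methanol should remove the three MOM groups as dimethoxymethane under conditions known to spare geranyl and prenyl chains ortho to phenols and too mild to open ring C, so C2 keeps its (S) configuration.

**Compound list**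
1 | 1,3-bis(methoxymethoxy)benzene | COCOc1cccc(OCOC)c1 | starting material
2 | geranyl bromide, (2E)-1-bromo-3,7-dimethylocta-2,6-diene | BrC/C=C(\C)CCC=C(C)C | starting material
3 | 2-lithio-1,3-bis(methoxymethoxy)benzene | [Li]c1c(OCOC)cccc1OCOC | intermediate
4 | 2-[(2E)-3,7-dimethylocta-2,6-dien-1-yl]-1,3-bis(methoxymethoxy)benzene | COCOc1cccc(OCOC)c1C/C=C(\C)CCC=C(C)C | intermediate
5 | 2-{4-[(2E)-3,7-dimethylocta-2,6-dien-1-yl]-3,5-bis(methoxymethoxy)phenyl}-4,4,5,5-tetramethyl-1,3,2-dioxaborolane | COCOc1cc(B2OC(C)(C)C(C)(C)O2)cc(OCOC)c1C/C=C(\C)CCC=C(C)C | intermediate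
6 | 4-[(2E)-3,7-dimethylocta-2,6-dien-1-yl]-3,5-bis(methoxymethoxy)phenol | COCOc1cc(O)cc(OCOC)c1C/C=C(\C)CCC=C(C)C | intermediate
7 | 3-hydroxy-4,5-dimethoxybenzaldehyde | COc1cc(C=O)cc(O)c1OC | starting material
8 | 3,4-dimethoxy-5-(methoxymethoxy)benzaldehyde | COCOc1cc(C=O)cc(OC)c1OC | intermediate
9 | ethyl 3-[3,4-dimethoxy-5-(methoxymethoxy)phenyl]-3-oxopropanoate | CCOC(=O)CC(=O)c1cc(OC)c(OC)c(OCOC)c1 | intermediate
10 | ethyl (3R)-3-[3,4-dimethoxy-5-(methoxymethoxy)phenyl]-3-hydroxypropanoate | CCOC(=O)C[C@@H](O)c1cc(OC)c(OC)c(OCOC)c1 | intermediate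
11 | ethyl (3S)-3-[3,4-dimethoxy-5-(methoxymethoxy)phenyl]-3-{4-[(2E)-3,7-dimethylocta-2,6-dien-1-yl]-3,5-bis(methoxymethoxy)phenoxy}propanoate | CCOC(=O)C[C@H](Oc1cc(OCOC)c(C/C=C(\C)CCC=C(C)C)c(OCOC)c1)c1cc(OC)c(OC)c(OCOC)c1 | intermediate
12 | (3S)-3-[3,4-dimethoxy-5-(methoxymethoxy)phenyl]-3-{4-[(2E)-3,7-dimethylocta-2,6-dien-1-yl]-3,5-bis(methoxymethoxy)phenoxy}propanoic acid | OC(=O)C[C@H](Oc1cc(OCOC)c(C/C=C(\C)CCC=C(C)C)c(OCOC)c1)c1cc(OC)c(OC)c(OCOC)c1 | intermediate
13 | mixed anhydride of acid 12 with trifluoroacetic acid | O=C(OC(=O)C(F)(F)F)C[C@H](Oc1cc(OCOC)c(C/C=C(\C)CCC=C(C)C)c(OCOC)c1)c1cc(OC)c(OC)c(OCOC)c1 | intermediate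
14 | (2S)-2-[3,4-dimethoxy-5-(methoxymethoxy)phenyl]-6-[(2E)-3,7-dimethylocta-2,6-dien-1-yl]-5,7-bis(methoxymethoxy)-2,3-dihydro-4H-chromen-4-one | COc1cc([C@@H]2CC(=O)c3c(cc(OCOC)c(C/C=C(\C)CCC=C(C)C)c3OCOC)O2)cc(OCOC)c1OC | intermediate
15 | (2S)-6-[(2E)-3,7-dimethylocta-2,6-dien-1-yl]-5,7-dihydroxy-2-(3-hydroxy-4,5-dimethoxyphenyl)-2,3-dihydro-4H-chromen-4-one | COc1cc([C@@H]2CC(=O)c3c(cc(O)c(C/C=C(\C)CCC=C(C)C)c3O)O2)cc(O)c1OC | target

**Totals**
Total step count: 9. Longest linear sequence: 7 steps (7 → 8 → 9 → 10 → 11 → 12 → 14 → 15; steps 3 to 9).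

**Steps most likely to fail**

Step 8. The trifluoroacetic acid released may cleave MOM acetals (first the one peri to the new ketone, which would still converge in step 9) or protonate the geranyl alkenes. The activated acid may also fragment by retro-oxa-Michael loss of the phenol, and excess anhydride may trifluoroacetylate C8. Fallback (Parham-type anionic cycloacylation), setting out from 12 and returning at 14: acid 12 would be iodinated with N-iodosuccinimide in MeCN at 0 °C at a ring A carbon ortho to the ether oxygen, the two being equivalent again, to give the iodo acid F1. t-BuLi (3.1 equiv) in THF at −100 °C would then form the lithium carboxylate and exchange iodine for lithium to give the dilithio species F2. Its aryllithium adds to the carboxylate carbon to give the cyclic dilithium gem-diolate F3, which collapses to ketone 14 on aqueous work-up. No acid is present at any point, and the carboxylate cannot undergo E1cB elimination.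

Step 6. The activated β-hydroxy ester may eliminate to the cinnamate through its acidic α-CH, and partial ionisation of the benzylic alkoxyphosphonium ion may erode the enantiomeric purity. Fallback, setting out from 10 and returning at 12: the ester 10 would be reduced with LiBH4 in THF to the (R)-1-arylpropane-1,3-diol F4, and the primary OH silylated selectively (TBSCl, imidazole, CH2Cl2, 0 °C) to give the silyl ether F5. Mitsunobu coupling with 6 (PPh3, DIAD, toluene) on this substrate, which has no acidifying carbonyl, would give the (S)-aryl ether F6 with inversion. Desilylation (TBAF, THF) would give the primary alcohol F7, and oxidation with TEMPO (cat.) and PhI(OAc)2 in MeCN/H2O would give acid 12.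

Step 2. The iridium boryl catalyst and the pinacolborane formed may hydroborate, borylate or isomerise the geranyl alkenes in competition with the aromatic C–H borylation. Fallback, setting out from 1 and returning at 6, with the oxygen introduced before the alkenes are present: compound 1 would be borylated under the same iridium conditions to the arylboronic ester F8 (not isolated) and oxidised with H2O2/NaOH to 3,5-bis(methoxymethoxy)phenol F9. Silylation (TIPSCl, imidazole, DMF) would give the triisopropylsilyl ether F10. n-BuLi in THF at 0 °C would lithiate between the two MOM ethers, the bulky silyl ether being a poor director, to give the aryllithium F11. CuI-catalysed allylation with 2 would give the geranylated silyl ether F12, and TBAF in THF would release phenol 6.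

**Further compounds**
F1 | step 8 | (3S)-3-[3,4-dimethoxy-5-(methoxymethoxy)phenyl]-3-{4-geranyl-2-iodo-3,5-bis(methoxymethoxy)phenoxy}propanoic acid | OC(=O)C[C@H](Oc1cc(OCOC)c(C/C=C(\C)CCC=C(C)C)c(OCOC)c1I)c1cc(OC)c(OC)c(OCOC)c1
F2 | step 8 | dilithio species (lithium carboxylate and ring A aryllithium) from F1 | [Li]OC(=O)C[C@H](Oc1cc(OCOC)c(C/C=C(\C)CCC=C(C)C)c(OCOC)c1[Li])c1cc(OC)c(OC)c(OCOC)c1
F3 | step 8 | cyclic dilithium gem-diolate at C4 of the tris-MOM flavanone | COc1cc([C@@H]2CC(O[Li])(O[Li])c3c(cc(OCOC)c(C/C=C(\C)CCC=C(C)C)c3OCOC)O2)cc(OCOC)c1OC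
F4 | step 6 | (1R)-1-[3,4-dimethoxy-5-(methoxymethoxy)phenyl]propane-1,3-diol | OCC[C@@H](O)c1cc(OC)c(OC)c(OCOC)c1
F5 | step 6 | (1R)-3-(tert-butyldimethylsilyloxy)-1-[3,4-dimethoxy-5-(methoxymethoxy)phenyl]propan-1-ol | CC(C)(C)[Si](C)(C)OCC[C@@H](O)c1cc(OC)c(OC)c(OCOC)c1
F6 | step 6 | (S)-aryl ether of F5 with phenol 6 | CC(C)(C)[Si](C)(C)OCC[C@H](Oc1cc(OCOC)c(C/C=C(\C)CCC=C(C)C)c(OCOC)c1)c1cc(OC)c(OC)c(OCOC)c1
F7 | step 6 | (3S)-3-[3,4-dimethoxy-5-(methoxymethoxy)phenyl]-3-{4-geranyl-3,5-bis(methoxymethoxy)phenoxy}propan-1-ol | OCC[C@H](Oc1cc(OCOC)c(C/C=C(\C)CCC=C(C)C)c(OCOC)c1)c1cc(OC)c(OC)c(OCOC)c1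
F8 | step 2 | 2-[3,5-bis(methoxymethoxy)phenyl]-4,4,5,5-tetramethyl-1,3,2-dioxaborolane | COCOc1cc(B2OC(C)(C)C(C)(C)O2)cc(OCOC)c1
F9 | step 2 | 3,5-bis(methoxymethoxy)phenol | COCOc1cc(O)cc(OCOC)c1
F10 | step 2 | [3,5-bis(methoxymethoxy)phenoxy]triisopropylsilane | COCOc1cc(O[Si](C(C)C)(C(C)C)C(C)C)cc(OCOC)c1
F11 | step 2 | [4-lithio-3,5-bis(methoxymethoxy)phenoxy]triisopropylsilane | [Li]c1c(OCOC)cc(O[Si](C(C)C)(C(C)C)C(C)C)cc1OCOC
F12 | step 2 | [4-geranyl-3,5-bis(methoxymethoxy)phenoxy]triisopropylsilane | COCOc1cc(O[Si](C(C)C)(C(C)C)C(C)C)cc(OCOC)c1C/C=C(\C)CCC=C(C)C
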